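**Two plateaus.** The ochre run levels off higher than the teal run, and I ask what that height is worth for the flask below. Solid substrate dissolves to starting material, reagent turns this into target, and target may pass into isomer of the product B.

| flask | solid substrate | reagent | temperature | remark | time |
|---|---|---|---|---|---|
| teal | 0.10 M | 0.20 M | 25 °C | the very flask that is asked about, followed so far |  |
| ochre | 0.067 M | 0.20 M | 31 °C | run made earlier |  |
| flask | 0.10 M | 0.200 M | 25 °C |  | 8.0 d |

| run | time / h | target / % | solid substrate / % |
|---|---|---|---|
| teal | 6.00 | 14.3 | 0.6 |
| teal | 20.0 | 10.1 | 0 |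
| teal | 30.0 | 9.5 | 0 |
| teal | 50.0 | 10.8 | 0 |
| teal | 72.0 | 10.2 | 0.3 |
| teal | 96.0 | 11.5 | 0.9 |
| teal | 120 | 11.4 | 0 |
| ochre | 2.50 | 16.9 | 0.1 |
| ochre | 8.00 | 17.5 | 1.2 |
| ochre | 15.0 | 21.5 | 0 |
| ochre | 20.0 | 17.9 | 0.6 |
| ochre | 30.0 | 20.0 | 0 |
| ochre | 40.0 | 19.1 | 1.5 |
| ochre | 48.0 | 20.9 | 0 |

(each reading ± 1 percentage point)

- solid substrate is a solid; its amount is given per volume of the solution
- target taken out counts as made
- on the list of suspects stand: target <-> isomer of the product B; solid substrate <-> starting material; reagent + other conformer -> isomer of the product A; starting material + reagent -> target; starting material <-> other conformer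
- at the start none of the solid substrate is in solution
- additions bring no volume worth counting

- cedar: at 8.0 d raise the temperature by 25 K, then wait 4.0 d
- birch: at 8.0 d add reagent, 50.0 % of the amount charged, then wait 4.0 d
- maple: change nothing and wait 4.0 d more
- elm: at 8.0 d take out 90 % of the target then present, then wait 4.0 d

- target, in percent of the solid substrate first charged, at 8.0 d
- what to do for the largest gain in target; "none" if nothing gains more than 2 percentage points (cedar / birch / maple / elm / none)
- target present, with what was taken out counted in, in percent of the solid substrate first charged, after maple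
- target present, with what was taken out counted in, in percent of the solid substrate first charged, after elm

**The ratio.** Teal target averages 10.6 % from 20.0 h on, and ochre target 19.9 % from 15.0 h on. From teal I take W = 8.45, the parts of the charge outside target per part of target on the plateau. Ochre reads 4.03. The suspect step between target and isomer of the product B is first order both ways, so its ratio holds no concentration, and I read the change in W as an effect of temperature (thermodynamic control). That gives a heat of 93.0 kJ mol⁻¹. Cedar's rise of 25 K then brings W to 0.464, which is 68.3 % target.

**Turned round.** With W frozen at 25 °C, maple stays on the plateau. Elm takes out 90 % of the target, and the remainder refills at the same W, so I count 19.1 %. For elm to beat heating, W after the rise would have to stay above 4.24. The ochre reading at 31 °C is already lower than that. I commit to cedar.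

**The forecast.** It gives 10.7 % now, 10.7 % after maple and 14.5 % after elm, which is less than my count for elm, and it chooses elm, where I choose cedar. Its ground: “Ochre's higher plateau mixes concentration and temperature effects”.

**The flask.** The flask gives 10.7 % now, and cedar gains 50 percentage points, against 8.5 points for elm, whose target with what was taken out counted in comes to 19.2 %. Target and isomer of the product B relax with a half-life of 0.993 h, both ways together, which is short against 8.0 d. Cedar's target of 61.0 % puts W at 0.639, against my 0.464.

    target ⇌ isomer of the product B (K = 7.14, k = 0.0102 min⁻¹, Ea = 102 kJ mol⁻¹, ΔH = −90.0 kJ mol⁻¹)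
    solid substrate ⇌ starting material, rate k2*(cs2 - [starting material]) while solid is left; crystals form when [starting material] > cs2 (solubility = 0.0800 M, k = 0.0290 min⁻¹)
    reagent + other conformer → isomer of the product A (k = 0.0163 M⁻¹ min⁻¹, Ea = 58.0 kJ mol⁻¹)
    starting material + reagent → target (k = 0.0164 M⁻¹ min⁻¹, Ea = 79.0 kJ mol⁻¹)
    starting material ⇌ other conformer (K = 0.184, k = 0.00214 min⁻¹, Ea = 91.0 kJ mol⁻¹, ΔH = 11.0 kJ mol⁻¹)
    (constants at 25 °C)

**Second flask.** For a neighbouring flask kept at 50 °C from the start, my W reckoned for that temperature is 0.464, which gives 68.3 % target. The computed value is 62.5 %, which is a W of 0.600.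

(The earlier runs and the new flask were computed with made-up constants; noise was put on by code.)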